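**Plan**

- **Cuts, in retrosynthetic order:** the three O–CH3 bonds; CH2 back to C=O at the bridge carbon attached to ring C; the ether O–C bond to ring C, which opens the macrocycle; the CH2–C(=O) bond of the C–D bridge; the A–D biaryl bond; the CH2–CH2 bond of the A–B bridge.
- **Enabling feature:** ring C is a 1,4-phenylene carrying only the ether oxygen at C-1 and the first carbon of the C–D bridge at C-4. Once that bridge carbon is a ketone, an acyl group stands para to C-1, so a fluoride there can be displaced by addition-elimination with no activating atom foreign to the skeleton.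
- **Forward order:** ring B ylide plus ring A formyl boronate (Wittig, then hydrogenation); Suzuki coupling to the ring D bromoaldehyde; olefination/hydrolysis that adds ring C as a 4-fluorophenyl ketone; closure of the only new ring, the 16-membered macrocycle; deoxygenation; demethylation.
- **Why this order:** the ketone is installed only after the ring A aldehyde has been consumed. A biaryl with CHO on ring A and CH2C(=O)Ar on ring D would condense to a phenanthrene under any base.
- **Stereochemistry:** the target has no stereocentre and its biaryl axis bears no descriptor, so nothing has to be set.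

Key step: step 10

Assumption: because the target string carries no stereodescriptor, the A–D biaryl axis is treated as stereochemically undefined, and all macrocycles are drawn without axial configuration.

**Step 1**
Reactants: 1 isovanillin (3-hydroxy-4-methoxybenzaldehyde)
Product: 2 3-(benzyloxy)-4-methoxybenzaldehyde
Conditions: BnBr, K2CO3, DMF, rt
Reagents that add atoms: benzyl bromide, BrCc1ccccc1
Why: Williamson etherification of the only acidic OH; the benzyl group masks the ring B phenol during ylide chemistry and later leaves in the same operation that saturates the stilbene.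

**Step 2**
Reactants: 2 3-(benzyloxy)-4-methoxybenzaldehyde
Product: 3 [3-(benzyloxy)-4-methoxyphenyl]methanol
Conditions: NaBH4, MeOH, 0 °C
Reagents that add atoms: none
Why: Borohydride reduction of an aromatic aldehyde, to which both ether groups are inert.

**Step 3**
Reactants: 3 [3-(benzyloxy)-4-methoxyphenyl]methanol
Product: 4 [3-(benzyloxy)-4-methoxybenzyl]triphenylphosphonium bromide
Conditions: PPh3·HBr, MeCN, reflux
Reagents that add atoms: triphenylphosphine hydrobromide, [Br-].c1ccc(cc1)[PH+](c1ccccc1)c1ccccc1
Why: Acid-promoted SN1-type substitution, in which the electron-rich benzylic alcohol is ionised and trapped by PPh3, gives the Wittig salt directly and avoids a labile benzylic bromide.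

**Step 4**
Reactants: 5 2-formyl-4-methoxyphenylboronic acid
Product: 6 5-methoxy-2-(4,4,5,5-tetramethyl-1,3,2-dioxaborolan-2-yl)benzaldehyde
Conditions: pinacol, toluene, reflux (Dean–Stark)
Reagents that add atoms: pinacol, CC(C)(O)C(C)(C)O
Why: Boronic ester formation by condensation with a 1,2-diol, driven by azeotropic removal of water, removes the acidic B–OH groups that would quench the ylide of the next step.

**Step 5**
Reactants: 4 [3-(benzyloxy)-4-methoxybenzyl]triphenylphosphonium bromide; 6 5-methoxy-2-(4,4,5,5-tetramethyl-1,3,2-dioxaborolan-2-yl)benzaldehyde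
Product: 8 A–B stilbene boronate (E/Z mixture), via ylide 7 (not isolated)
Conditions: KOtBu, THF, 0 °C; then 6, 0 °C to rt
Reagents that add atoms: none
Why: Wittig olefination of an aromatic aldehyde with a semi-stabilised benzylic ylide tolerates the aryl pinacol boronate, and the alkene geometry is irrelevant because the double bond is saturated next.

**Step 6**
Reactants: 8 A–B stilbene boronate
Product: 9 A–B bibenzyl boronate phenol, 2-methoxy-5-{2-[5-methoxy-2-(4,4,5,5-tetramethyl-1,3,2-dioxaborolan-2-yl)phenyl]ethyl}phenol
Conditions: H2 (1 atm), Pd/C, EtOAc/EtOH, rt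
Reagents that add atoms: none
Why: Heterogeneous catalytic hydrogenation saturates the stilbene and hydrogenolyses the benzyl ether in one operation, at a stage where no carbonyl group is present and the aryl–boron bond is inert.

**Step 7**
Reactants: 9 A–B bibenzyl boronate phenol; 10 2-bromo-3-methoxybenzaldehyde
Product: 11 2'-[2-(3-hydroxy-4-methoxyphenyl)ethyl]-4',6-dimethoxybiphenyl-2-carbaldehyde
Conditions: Pd(OAc)2, SPhos, K3PO4, toluene/H2O, 90 °C
Reagents that add atoms: none
Why: Suzuki–Miyaura coupling with a bulky electron-rich biarylphosphine is established for tri-ortho-substituted biaryls, and since no enolisable ketone is yet present, base-induced aldol ring closure across the new axis cannot take place.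

**Step 8**
Reactants: 12 4-fluorobenzaldehyde
Product: 14 diphenyl [(4-fluorophenyl)(phenylamino)methyl]phosphonate (racemic), via imine 13 (not isolated)
Conditions: PhNH2, iPrOH, rt; then (PhO)2P(O)H, rt
Reagents that add atoms: aniline, Nc1ccccc1; diphenyl phosphite, O=[PH](Oc1ccccc1)Oc1ccccc1
Why: Kabachnik–Fields three-component condensation, in which the phosphite adds to the preformed imine, gives a crystalline N,P-acetal whose stereocentre is lost in the next step.

**Step 9**
Reactants: 11 2'-[2-(3-hydroxy-4-methoxyphenyl)ethyl]-4',6-dimethoxybiphenyl-2-carbaldehyde; 14 diphenyl [(4-fluorophenyl)(phenylamino)methyl]phosphonate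
Product: 16 seco fluoro ketone phenol, via enamine 15 (not isolated)
Conditions: Cs2CO3, THF/iPrOH, rt; then 2 M HCl, rt
Reagents that add atoms: water, O
Why: Horner–Wadsworth–Emmons olefination of the aldehyde with the N,P-acetal anion gives an enamine whose acid hydrolysis places the carbonyl on the ring C side of the new bridge, the ring B phenoxide being a spectator at room temperature.

**Step 10**
Reactants: 16 seco fluoro ketone phenol
Product: 19 macrocyclic bridge ketone, via caesium phenoxide 17 (not isolated), via Meisenheimer adduct 18 (not isolated)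
Conditions: Cs2CO3 (2 equiv), degassed DMSO, 120 °C, Ar; 16 added by syringe pump over 12 h, final 2 mM
Reagents that add atoms: none
Why: Cs2CO3 converts the only free hydroxyl, that of ring B, into caesium phenoxide 17, whose oxygen adds to the fluorine-bearing carbon of ring C to give Meisenheimer adduct 18 with the charge on the para acyl oxygen, and loss of fluoride restores ring C as the diaryl ether. The closest known chemistry is the SNAr etherification of 4-fluorophenyl ketones by phenoxides, run under pseudo-high dilution for macrocyclic aryl ether ketones, together with SNAr cycloetherification of activated aryl fluorides in cyclophane synthesis. The one new ring, 16-membered, closes end to end, formally by 16-endo-trig addition followed by elimination, and the preformed A–D biaryl holds both arms on the same flank, which brings the reacting ends together. No stereocentre is created. The step needs O-arylation to win over enolate chemistry and chain growth: the bridge CH2 is about as acidic as the phenol, but its enolate cannot reach the para carbon of its own ring, switches ring C off as an acceptor only reversibly, and can otherwise react only between molecules, which slow addition at 2 mM suppresses. DMSO is chosen over DMF so that no dimethylamine competes for the fluoride, and exclusion of oxygen prevents autoxidation of the enolate.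

**Step 11**
Reactants: 19 macrocyclic bridge ketone
Product: 21 trimethyl ether of the target, via benzylic alcohol 20 (not isolated)
Conditions: Et3SiH, CF3CO2H, CH2Cl2, 0 °C to rt
Reagents that add atoms: none
Why: Ionic hydrogenation (Kursanov–Parnes type) delivers hydride to the protonated aryl ketone and then to the benzylic position, which ionises easily thanks to the para aryloxy oxygen of ring C, while the only ring carbon within reach for transannular Friedel–Crafts attack, the free ortho carbon of ring A next to the axis, is meta to its methoxy group and not activated.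

**Step 12**
Reactants: 21 trimethyl ether of the target
Product: 23 target, via tris(dibromoboryl) ether 22 (not isolated)
Conditions: BBr3, CH2Cl2, −78 °C to rt; then H2O
Reagents that add atoms: none
Why: BBr3 cleavage of aryl methyl ethers proceeds by boron coordination and SN2 removal of each methyl group by bromide, whereas the diaryl ether offers no sp3 C–O bond and stays intact.

**Compound list**

1 | isovanillin (3-hydroxy-4-methoxybenzaldehyde) | COc1ccc(C=O)cc1O | starting material
2 | 3-(benzyloxy)-4-methoxybenzaldehyde | COc1ccc(C=O)cc1OCc1ccccc1 | intermediate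
3 | [3-(benzyloxy)-4-methoxyphenyl]methanol | COc1ccc(CO)cc1OCc1ccccc1 | intermediate
4 | [3-(benzyloxy)-4-methoxybenzyl]triphenylphosphonium bromide | COc1ccc(C[P+](c2ccccc2)(c2ccccc2)c2ccccc2)cc1OCc1ccccc1.[Br-] | intermediate
5 | 2-formyl-4-methoxyphenylboronic acid | COc1ccc(B(O)O)c(C=O)c1 | starting material
6 | 5-methoxy-2-(4,4,5,5-tetramethyl-1,3,2-dioxaborolan-2-yl)benzaldehyde | COc1ccc(B2OC(C)(C)C(C)(C)O2)c(C=O)c1 | intermediate
7 | [3-(benzyloxy)-4-methoxybenzylidene]triphenylphosphorane (ylide, formed in the flask) | COc1ccc(C=P(c2ccccc2)(c2ccccc2)c2ccccc2)cc1OCc1ccccc1 | intermediate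
8 | A–B stilbene boronate, 2-{2-[2-(3-benzyloxy-4-methoxyphenyl)ethenyl]-4-methoxyphenyl}-4,4,5,5-tetramethyl-1,3,2-dioxaborolane (E/Z mixture, no descriptor) | COc1ccc(B2OC(C)(C)C(C)(C)O2)c(C=Cc2ccc(OC)c(OCc3ccccc3)c2)c1 | intermediate
9 | A–B bibenzyl boronate phenol, 2-methoxy-5-{2-[5-methoxy-2-(4,4,5,5-tetramethyl-1,3,2-dioxaborolan-2-yl)phenyl]ethyl}phenol | COc1ccc(B2OC(C)(C)C(C)(C)O2)c(CCc2ccc(OC)c(O)c2)c1 | intermediate
10 | 2-bromo-3-methoxybenzaldehyde | COc1cccc(C=O)c1Br | starting material
11 | 2'-[2-(3-hydroxy-4-methoxyphenyl)ethyl]-4',6-dimethoxybiphenyl-2-carbaldehyde | COc1ccc(c(c1)CCc1ccc(OC)c(O)c1)-c1c(OC)cccc1C=O | intermediate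
12 | 4-fluorobenzaldehyde | O=Cc1ccc(F)cc1 | starting material
13 | (E)-N-(4-fluorobenzylidene)aniline (formed in the flask) | Fc1ccc(/C=N/c2ccccc2)cc1 | intermediate
14 | diphenyl [(4-fluorophenyl)(phenylamino)methyl]phosphonate (racemic) | O=P(Oc1ccccc1)(Oc1ccccc1)C(Nc1ccccc1)c1ccc(F)cc1 | intermediate
15 | enamine, 5-{2-[2'-(2-anilino-2-(4-fluorophenyl)ethenyl)-4,6'-dimethoxybiphenyl-2-yl]ethyl}-2-methoxyphenol (geometry undefined, formed in the flask) | COc1ccc(c(c1)CCc1ccc(OC)c(O)c1)-c1c(OC)cccc1C=C(Nc1ccccc1)c1ccc(F)cc1 | intermediate
16 | seco fluoro ketone phenol, 1-(4-fluorophenyl)-2-{2'-[2-(3-hydroxy-4-methoxyphenyl)ethyl]-4',6-dimethoxybiphenyl-2-yl}ethan-1-one | COc1ccc(c(c1)CCc1ccc(OC)c(O)c1)-c1c(OC)cccc1CC(=O)c1ccc(F)cc1 | intermediate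
17 | caesium phenoxide of 16 (ring B oxygen deprotonated, formed in the flask) | COc1ccc(c(c1)CCc1ccc(OC)c([O-])c1)-c1c(OC)cccc1CC(=O)c1ccc(F)cc1.[Cs+] | intermediate
18 | Meisenheimer adduct, macrocycle in which ring C is a cyclohexa-2,5-dienylidene whose sp3 carbon bears F and the ring B oxygen, charge on the enolate oxygen, caesium salt (formed in the flask) | COc1ccc2c(c1)CCc1ccc(OC)c(c1)OC1(F)C=CC(C=C1)=C([O-])Cc1cccc(OC)c1-2.[Cs+] | intermediate
19 | macrocyclic bridge ketone (16-membered ring, C=O on the bridge carbon attached to ring C, three OMe) | COc1ccc2c(c1)CCc1ccc(OC)c(c1)Oc1ccc(cc1)C(=O)Cc1cccc(OC)c1-2 | intermediate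
20 | macrocyclic benzylic alcohol (racemic, formed in the flask) | COc1ccc2c(c1)CCc1ccc(OC)c(c1)Oc1ccc(cc1)C(O)Cc1cccc(OC)c1-2 | intermediate
21 | trimethyl ether of the target | COc1ccc2c(c1)CCc1ccc(OC)c(c1)Oc1ccc(cc1)CCc1cccc(OC)c1-2 | intermediate
22 | tris(dibromoboryl) ether of the target (formed in the flask) | BrB(Br)Oc1ccc2c(c1)CCc1ccc(OB(Br)Br)c(c1)Oc1ccc(cc1)CCc1cccc(OB(Br)Br)c1-2 | intermediate
23 | target | Oc1ccc2c(c1)CCc1ccc(O)c(c1)Oc1ccc(cc1)CCc1cccc(O)c1-2 | target

**Count**

Total step count: 12.
Longest linear sequence: 10 steps from isovanillin (steps 1, 2, 3, 5, 6, 7, 9, 10, 11, 12).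

**Steps most likely to fail**

**Step 10, the macrocyclisation.**
- What may go wrong: etherification between molecules may outrun ring closure. The substrate may also rest as its unreactive enolate, so that long heating erodes material.
- Fallback: the same oxygen–ring C bond is closed by a copper-mediated Ullmann coupling on a substrate that holds no ketone. It sets out from aldehyde 11.
- Wittig olefination uses (4-bromobenzylidene)triphenylphosphorane F1, generated in THF from commercial (4-bromobenzyl)triphenylphosphonium bromide and KOtBu, with one extra equivalent of base for the phenol. It should give 5-{2-[2'-(4-bromostyryl)-4,6'-dimethoxybiphenyl-2-yl]ethyl}-2-methoxyphenol F2.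
- Hydrogenation over Pt/C (H2, 1 atm, EtOAc), which spares the C–Br bond, should give 5-{2-[2'-(4-bromophenethyl)-4,6'-dimethoxybiphenyl-2-yl]ethyl}-2-methoxyphenol F3.
- CuO, K2CO3, pyridine at reflux under high dilution then closes the ring. The route is rejoined at trimethyl ether 21, so step 11 is no longer needed.

**Step 7, the hindered biaryl coupling.**
- What may go wrong: protodeboronation of the electron-rich, ortho-alkylated boronate may outpace the slow transmetalation at a doubly ortho-substituted arylpalladium bromide, wasting an advanced fragment.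
- Fallback: the axis is built first from small partners and the A–B bridge is attached afterwards. It sets out from 10, 5 and ylide 7 (from 4) and replaces steps 4 to 7.
- Bromoaldehyde 10 is masked (ethylene glycol, TsOH, toluene, Dean–Stark) as 2-(2-bromo-3-methoxyphenyl)-1,3-dioxolane F4.
- Suzuki coupling with an excess of the inexpensive boronic acid 5 (Pd(PPh3)4, Na2CO3, DME/H2O, 85 °C) should give 2'-(1,3-dioxolan-2-yl)-4,6'-dimethoxybiphenyl-2-carbaldehyde F5. Its second carbonyl is masked and cannot enolise.
- Wittig reaction with ylide 7 should give the benzyl-protected stilbene acetal F6.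
- H2 over Pd/C in EtOAc should give the bibenzyl phenol acetal F7.
- 1 M HCl in THF releases the aldehyde, and the route is rejoined at 11.

**Step 11, the deoxygenation.**
- What may go wrong: in strong acid, transannular Friedel–Crafts capture of the ionised benzylic position by a neighbouring anisole ring may occur. The reduction may also stall before the second hydride transfer.
- Fallback: the carbocation regime is avoided. It sets out from ketone 19.
- NaBH4 in MeOH/THF should give alcohol 20, now isolated.
- Catalytic hydrogenolysis of its benzylic C–O bond (H2, Pd/C, AcOH, rt to 50 °C) comes back to the route at 21.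

**Further compounds**

F1 | step 10 | (4-bromobenzylidene)triphenylphosphorane | Brc1ccc(C=P(c2ccccc2)(c2ccccc2)c2ccccc2)cc1
F2 | step 10 | 5-{2-[2'-(4-bromostyryl)-4,6'-dimethoxybiphenyl-2-yl]ethyl}-2-methoxyphenol (E/Z mixture) | COc1ccc(c(c1)CCc1ccc(OC)c(O)c1)-c1c(OC)cccc1C=Cc1ccc(Br)cc1
F3 | step 10 | 5-{2-[2'-(4-bromophenethyl)-4,6'-dimethoxybiphenyl-2-yl]ethyl}-2-methoxyphenol | COc1ccc(c(c1)CCc1ccc(OC)c(O)c1)-c1c(OC)cccc1CCc1ccc(Br)cc1
F4 | step 7 | 2-(2-bromo-3-methoxyphenyl)-1,3-dioxolane | COc1cccc(C2OCCO2)c1Br
F5 | step 7 | 2'-(1,3-dioxolan-2-yl)-4,6'-dimethoxybiphenyl-2-carbaldehyde | COc1ccc(c(C=O)c1)-c1c(OC)cccc1C1OCCO1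
F6 | step 7 | benzyl-protected stilbene acetal, 2-{2'-[2-(3-benzyloxy-4-methoxyphenyl)ethenyl]-4',6-dimethoxybiphenyl-2-yl}-1,3-dioxolane (E/Z mixture) | COc1ccc(c(c1)C=Cc1ccc(OC)c(OCc2ccccc2)c1)-c1c(OC)cccc1C1OCCO1
F7 | step 7 | bibenzyl phenol acetal, 5-{2-[2'-(1,3-dioxolan-2-yl)-4,6'-dimethoxybiphenyl-2-yl]ethyl}-2-methoxyphenol | COc1ccc(c(c1)CCc1ccc(OC)c(O)c1)-c1c(OC)cccc1C1OCCO1
F0 | step 11 | none | none
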